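**Retrosynthetic overview**
- The two phenols are unmasked last from benzyl ethers. The C3 ester comes from the (2R,3R)-3-alcohol and (R)-2-methylbutanoic acid, and the C3–O bond from oxidation of the C3=C4 silyl enol ether on the face away from the C2 phenyl.
- Key disconnection: C2–C3 of ring C. Seen from O1, the C2 carbon with its hydrogen and phenyl ring B is an O-benzyl group on ring A. One benzyl ether of a symmetric 2,4,6-tris(benzyloxy)phenyl diazomethyl ketone therefore supplies C2 and ring B when the rhodium carbenoid at C3 inserts enantioselectively into its benzylic C–H bond; the other two benzyl groups stay as the O5 and O7 protecting groups.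
- The diazo ketone comes from the catalogue flavonoid building block 1-[2,4-bis(benzyloxy)-6-hydroxyphenyl]ethan-1-one by benzylation of its one free, chelated hydroxyl and detrifluoroacetylative diazo transfer.
- Ring order: ring A is bought, ring B is one of the two equivalent ortho benzyl groups of the tribenzyl ether, and ring C is the only ring formed (step 3). C2 is set by the catalyst in step 3, C3 by substrate control in step 5, and the acyl α-carbon is bought.

Key step: step 3

Assumption: one enantiomer of Rh2(PTTL)4 is taken to favour the (2S) flavanone; which one is not assigned in advance.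

**Step 1**
Reactants: 1 1-[2,4-bis(benzyloxy)-6-hydroxyphenyl]ethan-1-one; 2 benzyl bromide
Product: 3 1-[2,4,6-tris(benzyloxy)phenyl]ethan-1-one
Conditions: BnBr (1.3 equiv), K2CO3 (2 equiv), DMF, 70 °C
Reagents that add atoms: none
Why: Williamson ether synthesis; the one free hydroxyl is hydrogen-bonded to the ketone, so warming in a dipolar aprotic solvent is used to free the potassium phenoxide, which in DMF should be benzylated on oxygen and not on carbon.

**Step 2**
Reactants: 3 1-[2,4,6-tris(benzyloxy)phenyl]ethan-1-one
Product: 5 2-diazo-1-[2,4,6-tris(benzyloxy)phenyl]ethan-1-one, via trifluoroacetyl diketone 4 (not isolated)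
Conditions: LiHMDS, THF, −78 °C; CF3CO2CH2CF3, −78 °C; 5% HCl aq work-up; then p-ABSA, Et3N, H2O (1 equiv), MeCN, rt
Reagents that add atoms: 4-acetamidobenzenesulfonyl azide, CC(=O)Nc1ccc(cc1)S(=O)(=O)N=[N+]=[N-] (the two diazo nitrogens); 2,2,2-trifluoroethyl trifluoroacetate, FC(F)(F)C(=O)OCC(F)(F)F (trifluoroacetyl group, kept only in 4)
Why: Detrifluoroacetylative Regitz-type diazo transfer; C-trifluoroacetylation of the lithium enolate activates the methyl ketone, and the triazoline formed with the sulfonyl azide should fragment with loss of the trifluoroacetyl group as the N-acylsulfonamide.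

**Step 3**
Reactants: 5 2-diazo-1-[2,4,6-tris(benzyloxy)phenyl]ethan-1-one
Product: 6 (2S)-5,7-bis(benzyloxy)-2-phenylchroman-4-one
Conditions: Rh2(PTTL)4 [dirhodium tetrakis[N-phthaloyl-tert-leucinate]] (2 mol%; whichever enantiomer delivers the (2S) flavanone), toluene, 0 °C, slow addition of 5 at high dilution, Ar
Reagents that add atoms: none
Why: The divalent rhodium dimer binds the diazo carbon and expels N2 to give an electrophilic acceptor-only carbenoid at C3, which should insert into a C–H bond of an ortho OCH2Ph group through a concerted, asynchronous three-centre transition state with hydride-like transfer to carbon, forming C2–C3. The closest known reaction type is the dirhodium carboxylate-catalysed intramolecular C–H insertion of ortho-alkoxyaryl diazo ketones to chroman-4-ones, which has also been run enantioselectively with chiral carboxylates. Ring C closes as a six-membered ring by 1,6-insertion, the aryl ketone holding C3 and the ether methylene in a rigid cis arrangement; rotation about the aryl–carbonyl bond exchanges the two ortho benzyloxy groups, so either gives the same product. C2 is set by the catalyst alone: the four phthalimido groups wall a chiral pocket around the axial carbenoid and should distinguish the two enantiotopic benzylic hydrogens by forcing the phenyl group away from the walls. Insertion must outrun attack of the carbenoid on the lone pair of O1 (five-membered oxonium ylide, then Stevens 1,2-benzyl shift), carbene dimerisation and addition to a benzyl ring. O1 is a weak donor because it is conjugated through ring A with the C4 carbonyl, the C–H bond is activated twice (alpha to oxygen and benzylic), and slow addition in a non-coordinating solvent should suppress the bimolecular paths.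

**Step 4**
Reactants: 6 (2S)-5,7-bis(benzyloxy)-2-phenylchroman-4-one
Product: 7 (2S)-5,7-bis(benzyloxy)-2-phenyl-4-(trimethylsilyloxy)-2H-chromene
Conditions: TMSOTf, Et3N, CH2Cl2, 0 °C, dark; cold NaHCO3 aq work-up, crude used at once
Reagents that add atoms: trimethylsilyl trifluoromethanesulfonate, C[Si](C)(C)OS(=O)(=O)C(F)(F)F
Why: Soft enolisation; O-silylation of the C4 carbonyl followed by amine deprotonation at C3 forms no free enolate, so β-elimination of the O1 phenoxide (retro-oxa-Michael opening, which would racemise C2) should not occur.

**Step 5**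
Reactants: 7 (2S)-5,7-bis(benzyloxy)-2-phenyl-4-(trimethylsilyloxy)-2H-chromene
Product: 9 (2R,3R)-5,7-bis(benzyloxy)-3-hydroxy-2-phenylchroman-4-one, via silyloxy epoxide 8 (not isolated)
Conditions: DMDO (1.2 equiv), acetone/CH2Cl2, −40 → 0 °C; then 0.5 M HCl aq, THF, 0 °C
Reagents that add atoms: dimethyldioxirane, CC1(C)OO1
Why: Rubottom oxidation; the dioxirane should epoxidise the electron-rich C3=C4 bond from the face opposite the C2 phenyl (substrate control by C2), and hydrolytic opening of the silyloxy epoxide with loss of silanol restores the C4 ketone and gives the 2,3-trans alcohol, which is also the more stable diequatorial epimer.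

**Step 6**
Reactants: 9 (2R,3R)-5,7-bis(benzyloxy)-3-hydroxy-2-phenylchroman-4-one; 10 (R)-2-methylbutanoic acid
Product: 11 (2R,3R)-5,7-bis(benzyloxy)-4-oxo-2-phenylchroman-3-yl (2R)-2-methylbutanoate
Conditions: DCC, DMAP (0.1 equiv), CH2Cl2, 0 °C → rt
Reagents that add atoms: none
Why: Steglich esterification; the acylpyridinium should acylate the secondary alcohol without strong base, so C2 and C3 stay intact and the α-centre of the acid is not lost through ketene formation.

**Step 7**
Reactants: 11 (2R,3R)-5,7-bis(benzyloxy)-4-oxo-2-phenylchroman-3-yl (2R)-2-methylbutanoate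
Product: 12 (2R,3R)-5,7-dihydroxy-4-oxo-2-phenylchroman-3-yl (2R)-2-methylbutanoate
Conditions: H2 (1 atm), 10% Pd/C, EtOAc, rt, stopped after uptake of 2 equiv H2
Reagents that add atoms: none
Why: Catalytic hydrogenolysis; the two primary aryl benzyl ethers should cleave much faster than the secondary, ring-bound C2–O1 benzylic bond, and the ketone and ester are inert under these neutral conditions.

**Compound list**
1 | 1-[2,4-bis(benzyloxy)-6-hydroxyphenyl]ethan-1-one | CC(=O)c1c(O)cc(OCc2ccccc2)cc1OCc1ccccc1 | starting material
2 | benzyl bromide | BrCc1ccccc1 | starting material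
3 | 1-[2,4,6-tris(benzyloxy)phenyl]ethan-1-one | CC(=O)c1c(OCc2ccccc2)cc(OCc2ccccc2)cc1OCc1ccccc1 | intermediate
4 | 4,4,4-trifluoro-1-[2,4,6-tris(benzyloxy)phenyl]butane-1,3-dione | O=C(CC(=O)C(F)(F)F)c1c(OCc2ccccc2)cc(OCc2ccccc2)cc1OCc1ccccc1 | intermediate
5 | 2-diazo-1-[2,4,6-tris(benzyloxy)phenyl]ethan-1-one | [N-]=[N+]=CC(=O)c1c(OCc2ccccc2)cc(OCc2ccccc2)cc1OCc1ccccc1 | intermediate
6 | (2S)-5,7-bis(benzyloxy)-2-phenylchroman-4-one | O=C1C[C@@H](c2ccccc2)Oc2cc(OCc3ccccc3)cc(OCc3ccccc3)c21 | intermediate
7 | (2S)-5,7-bis(benzyloxy)-2-phenyl-4-(trimethylsilyloxy)-2H-chromene | C[Si](C)(C)OC1=C[C@@H](c2ccccc2)Oc2cc(OCc3ccccc3)cc(OCc3ccccc3)c21 | intermediate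
8 | (2R,3R,4R)-5,7-bis(benzyloxy)-3,4-epoxy-4-(trimethylsilyloxy)flavan, epoxide oxygen anti to the C2 phenyl | O1[C@H]2[C@]1(O[Si](C)(C)C)c1c(OCc3ccccc3)cc(OCc3ccccc3)cc1O[C@@H]2c1ccccc1 | intermediate
9 | (2R,3R)-5,7-bis(benzyloxy)-3-hydroxy-2-phenylchroman-4-one | O[C@H]1C(=O)c2c(OCc3ccccc3)cc(OCc3ccccc3)cc2O[C@@H]1c1ccccc1 | intermediate
10 | (R)-2-methylbutanoic acid | CC[C@@H](C)C(=O)O | starting material
11 | (2R,3R)-5,7-bis(benzyloxy)-4-oxo-2-phenylchroman-3-yl (2R)-2-methylbutanoate | CC[C@@H](C)C(=O)O[C@H]1C(=O)c2c(OCc3ccccc3)cc(OCc3ccccc3)cc2O[C@@H]1c1ccccc1 | intermediate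
12 | (2R,3R)-5,7-dihydroxy-4-oxo-2-phenylchroman-3-yl (2R)-2-methylbutanoate | CC[C@@H](C)C(=O)O[C@H]1C(=O)c2c(O)cc(O)cc2O[C@@H]1c1ccccc1 | target

**Total step count:** 7
**Longest linear sequence:** 7 steps (1 → 12)

**Steps most likely to fail**

Step 3. The carbenoid may be captured by the lone pair of O1 and rearrange by 1,2-benzyl shift instead of inserting, or the catalyst may discriminate poorly between the two benzylic hydrogens. If only the enantiomeric purity falls short, recrystallisation of 6 would be tried first. The fallback builds C2 by aryl transfer instead of C–H insertion and sets out from 1, whose free hydroxyl becomes O1. Condensation with N,N-dimethylformamide dimethyl acetal (toluene, 90 °C) should give (E)-1-[2,4-bis(benzyloxy)-6-hydroxyphenyl]-3-(dimethylamino)prop-2-en-1-one F1. Acid (HCl, CH2Cl2, rt) should close this with loss of dimethylamine to 5,7-bis(benzyloxy)-4H-chromen-4-one F2. Rhodium-catalysed asymmetric 1,4-addition of phenylboronic acid then gives 6, where the route is rejoined; the catalyst is [Rh(OH)(cod)]2 with the electron-poor atropisomeric bisphosphine 6,6'-dimethoxy-2,2'-bis[bis(3,4,5-trifluorophenyl)phosphino]biphenyl, in the enantiomeric form that delivers 2S, in toluene/H2O.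

Step 5. The silyloxy epoxide may rearrange or be over-oxidised towards the flavonol under the acidic opening, or the facial selectivity of epoxidation may be poor. The fallback sets out from 7 and replaces epoxidation by osmium-catalysed dihydroxylation of the enol ether (K2OsO2(OH)4 cat., NMO, acetone/H2O, 0 °C). Osmylation anti to the phenyl group and collapse of the silyl hemiketal with loss of silanol should give 9 directly in a neutral medium, where the route is rejoined. This fallback makes no new compound (F0).

Step 7. Hydrogenolysis may not stop at the two aryl benzyl ethers and may go on to reductive opening of ring C at the benzylic C2–O1 bond. The fallback sets out from 11 and removes the benzyl groups without hydrogen, by Lewis-acid cleavage with BCl3 and pentamethylbenzene as cation scavenger (CH2Cl2, −78 °C). The chelated O5 ether should go first and the ester should survive at this temperature. It returns at 12 and makes no new compound (F0).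

**Further compounds**
F1 | step 3 | (E)-1-[2,4-bis(benzyloxy)-6-hydroxyphenyl]-3-(dimethylamino)prop-2-en-1-one | CN(C)/C=C/C(=O)c1c(O)cc(OCc2ccccc2)cc1OCc1ccccc1
F2 | step 3 | 5,7-bis(benzyloxy)-4H-chromen-4-one | O=c1ccoc2cc(OCc3ccccc3)cc(OCc3ccccc3)c12
F0 | step 5 | none | none
F0 | step 7 | none | none
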